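**Retrosynthetic overview**

- The target comes from its octamethyl ether by BBr3. The seven-membered ring is closed last, by protonating a stilbene and Friedel–Crafts attack of a flanking 3,5-dimethoxyphenyl ring (the two rings are equivalent by C2 symmetry, and this closure sets the fifth stereocentre).
- The stilbene comes from decarboxylative dehydration of a β-hydroxy acid, made by an intermolecular Ivanov aldol between a bis(dihydrobenzofuran) aldehyde and the dianion of (2,4-dimethoxyphenyl)acetic acid; this bond joins the two fragments.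
- The aldehyde comes from a trans,trans-tetrahydrobenzodifuran, obtained by acid epimerisation of the cis,cis product of a double enantioselective rhodium-carbene C–H insertion into two 4-methoxybenzyl ethers.
- The bis-diazo precursor comes from a bis-hydrazone, from a 2,6-diaroyl-3,5-bis(4-methoxybenzyloxy)benzyl silyl ether, from a dibromide and two equivalents of 3,5-dimethoxybenzaldehyde, from 3,5-dihydroxybenzyl alcohol and two equivalents of 4-methoxybenzyl chloride.
- Ring order: both dihydrofuran rings together first, the seven-membered carbocycle last.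

Rh2(PTAD)4 (PTAD = N-phthaloyl-1-adamantylglycinate) is used as the catalyst antipode that gives the 3R,5R series.

**Route**

Step 1
Reactants: 1 3,5-dihydroxybenzyl alcohol; 2 4-methoxybenzyl chloride
Product: 3 [3,5-bis(4-methoxybenzyloxy)phenyl]methanol
Conditions: 2 (2.2 equiv in all), K2CO3 (3 equiv), KI (cat.), DMF, 60 °C
Reagents that add atoms: 4-methoxybenzyl chloride (second equivalent of 2), COc1ccc(CCl)cc1
Why: Double Williamson etherification in which each of the two phenoxides takes up one molecule of 2, while the benzylic alcohol is not deprotonated by carbonate and stays free.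

Step 2
Reactants: 3 [3,5-bis(4-methoxybenzyloxy)phenyl]methanol
Product: 4 [2,6-dibromo-3,5-bis(4-methoxybenzyloxy)phenyl]methanol
Conditions: NBS (2.1 equiv), MeCN, 0 °C to rt
Reagents that add atoms: N-bromosuccinimide, O=C1CCC(=O)N1Br
Why: Electrophilic aromatic bromination of the resorcinol diether ring goes ortho/para to the ether oxygens at C2 and C6, the position between the two ethers being the most hindered.

Step 3
Reactants: 4 [2,6-dibromo-3,5-bis(4-methoxybenzyloxy)phenyl]methanol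
Product: 5 {[2,6-dibromo-3,5-bis(4-methoxybenzyloxy)phenyl]methoxy}triisopropylsilane
Conditions: TIPSCl, imidazole, DMF, rt
Reagents that add atoms: triisopropylsilyl chloride, CC(C)[Si](Cl)(C(C)C)C(C)C
Why: Silyl protection of the primary alcohol; the TIPS ether survives organolithiums and hydrazine and offers no C–H bond within reach of the later carbene.

Step 4
Reactants: 5 {[2,6-dibromo-3,5-bis(4-methoxybenzyloxy)phenyl]methoxy}triisopropylsilane; 6 3,5-dimethoxybenzaldehyde
Product: 10 [2-{[(triisopropylsilyl)oxy]methyl}-4,6-bis(4-methoxybenzyloxy)-1,3-phenylene]bis[(3,5-dimethoxyphenyl)methanol] (diastereomer mixture), via monolithio bromide 7 (not isolated), via bromo lithium alkoxide 8 (not isolated), via lithio lithium alkoxide 9 (not isolated)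
Conditions: n-BuLi (1.05 equiv), THF, −78 °C; 6 (1.1 equiv); n-BuLi (1.1 equiv), −78 °C; 6 (1.2 equiv); H2O
Reagents that add atoms: 3,5-dimethoxybenzaldehyde (second equivalent of 6), COc1cc(C=O)cc(OC)c1
Why: Two successive bromine–lithium exchanges, each followed by 1,2-addition of the aryllithium to one molecule of 6 at −78 °C (cold enough to avoid silyl migration and Wittig rearrangement), install both diaryl carbinols, whose stereocentres are oxidised away in the next step.

Step 5
Reactants: 10 bis-carbinol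
Product: 11 [2-{[(triisopropylsilyl)oxy]methyl}-4,6-bis(4-methoxybenzyloxy)-1,3-phenylene]bis[(3,5-dimethoxyphenyl)methanone]
Conditions: Dess–Martin periodinane (2.5 equiv), NaHCO3, CH2Cl2, 0 °C to rt
Reagents that add atoms: none
Why: Dess–Martin oxidation of the two diaryl carbinols to ketones under buffered, non-acidic conditions that leave the benzyl and silyl ethers alone.

Step 6
Reactants: 11 diketone
Product: 12 bis-hydrazone of 11 (E/Z mixture)
Conditions: N2H4·H2O (30 equiv), AcOH (cat.), EtOH, 100 °C, sealed tube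
Reagents that add atoms: hydrazine (as monohydrate), NN
Why: Hydrazone condensation at both ketones, forced with excess hydrazine and heat because each ketone is flanked by two ortho substituents.

Step 7
Reactants: 12 bis-hydrazone
Product: 14 triisopropyl{[(2S,3R,5R,6S)-3,5-bis(3,5-dimethoxyphenyl)-2,6-bis(4-methoxyphenyl)-2,3,5,6-tetrahydrobenzo[1,2-b:5,4-b']difuran-4-yl]methoxy}silane (cis,cis), via bis-diazo compound 13 (not isolated)
Conditions: activated MnO2, CH2Cl2, 0 °C, dark; filter; Rh2(PTAD)4 (2 mol%, enantiomer chosen for the configuration of 14), CH2Cl2, 0 °C, high dilution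
Reagents that add atoms: none
Why: Hydrazone dehydrogenation gives the diaryldiazomethanes, and a double intramolecular 1,5 C–H insertion of the donor/donor rhodium carbenes into the 4-methoxybenzylic ether C–H bonds closes both cis-dihydrofuran rings, the chiral carboxylate ligands fixing C3 and C5 as R (C2 and C6 as S); the minor meso-type diastereomer is removed by chromatography, which raises the ee of the C2-symmetric product.

Step 8
Reactants: 14 cis,cis silyl ether
Product: 15 triisopropyl{[(2R,3R,5R,6R)-3,5-bis(3,5-dimethoxyphenyl)-2,6-bis(4-methoxyphenyl)-2,3,5,6-tetrahydrobenzo[1,2-b:5,4-b']difuran-4-yl]methoxy}silane (trans,trans)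
Conditions: BF3·OEt2 (0.3 equiv), CH2Cl2, −20 to 0 °C
Reagents that add atoms: none
Why: Acid-mediated epimerisation; the C2–O and C6–O bonds ionise reversibly to 4-methoxybenzylic cations and reclose to the thermodynamically favoured trans rings, while C3 and C5 are not touched.

Step 9
Reactants: 15 trans,trans silyl ether
Product: 16 [(2R,3R,5R,6R)-3,5-bis(3,5-dimethoxyphenyl)-2,6-bis(4-methoxyphenyl)-2,3,5,6-tetrahydrobenzo[1,2-b:5,4-b']difuran-4-yl]methanol
Conditions: Bu4NF, THF, 0 °C to rt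
Reagents that add atoms: none
Why: Fluoride desilylation; no stereocentre is affected.

Step 10
Reactants: 16 benzylic alcohol
Product: 17 (2R,3R,5R,6R)-3,5-bis(3,5-dimethoxyphenyl)-2,6-bis(4-methoxyphenyl)-2,3,5,6-tetrahydrobenzo[1,2-b:5,4-b']difuran-4-carbaldehyde
Conditions: Dess–Martin periodinane, NaHCO3, CH2Cl2, 0 °C
Reagents that add atoms: none
Why: Dess–Martin oxidation to the non-enolisable aldehyde, buffered because acid would trigger a Bradsher-type cyclisation of the neighbouring dimethoxyphenyl rings onto the formyl group.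

Step 11
Reactants: 17 aldehyde; 18 (2,4-dimethoxyphenyl)acetic acid
Product: 20 2-(2,4-dimethoxyphenyl)-3-hydroxy-3-[(2R,3R,5R,6R)-3,5-bis(3,5-dimethoxyphenyl)-2,6-bis(4-methoxyphenyl)-2,3,5,6-tetrahydrobenzo[1,2-b:5,4-b']difuran-4-yl]propanoic acid (mixture at the two new centres), via dilithium enediolate 19 (not isolated)
Conditions: 18 (1.5 equiv), LiN(i-Pr)2 (3.1 equiv), THF, −78 to 0 °C; then 17, −78 to −30 °C; cold dilute HCl to pH 4
Reagents that add atoms: none
Why: Ivanov aldol addition; the small, reactive enediolate adds to the hindered aldehyde, the carboxylate adduct resists retro-aldol, and the two new centres are erased in step 12.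

Step 12
Reactants: 20 β-hydroxy acid
Product: 21 (2R,3R,5R,6R)-4-[(E)-2-(2,4-dimethoxyphenyl)ethenyl]-3,5-bis(3,5-dimethoxyphenyl)-2,6-bis(4-methoxyphenyl)-2,3,5,6-tetrahydrobenzo[1,2-b:5,4-b']difuran (any Z isomer is carried on)
Conditions: Me2NCH(OCH2CMe3)2 (5 equiv), toluene, 80 °C
Reagents that add atoms: none
Why: Decarboxylative dehydration (Grob-type fragmentation of the O-activated β-hydroxy carboxylate); the neopentyl acetal cannot esterify the acid, and both alkene isomers give the same cation in step 13.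

Step 13
Reactants: 21 stilbene
Product: 22 octamethyl ether of 23 (seven-membered ring closed, all five stereocentres R)
Conditions: CF3CO2H (10 equiv), CH2Cl2, −20 to 0 °C
Reagents that add atoms: none
Why: Markovnikov protonation gives the 2,4-dimethoxybenzylic cation, and intramolecular Friedel–Crafts alkylation by the ortho carbon of a flanking 3,5-dimethoxyphenyl ring (the two are equivalent by C2 symmetry) closes the seven-membered ring with the aryl group pseudo-axial on the face of the ring-fusion hydrogen, away from the ortho methoxy group of the attacking ring, which gives the R centre.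

Step 14
Reactants: 22 octamethyl ether
Product: 23 CNP0154047.1
Conditions: BBr3 (20 equiv), CH2Cl2, −78 to 20 °C; then H2O, 0 °C
Reagents that add atoms: none
Why: Lewis-acid cleavage of the eight aryl methyl ethers; the trans dihydrofuran rings are the thermodynamic form and persist, and no stereocentre is changed.

**Compound list**

1 | 3,5-dihydroxybenzyl alcohol | OCc1cc(O)cc(O)c1 | starting material
2 | 4-methoxybenzyl chloride | COc1ccc(CCl)cc1 | starting material
3 | [3,5-bis(4-methoxybenzyloxy)phenyl]methanol | COc1ccc(COc2cc(CO)cc(OCc3ccc(OC)cc3)c2)cc1 | intermediate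
4 | [2,6-dibromo-3,5-bis(4-methoxybenzyloxy)phenyl]methanol | OCc1c(Br)c(OCc2ccc(OC)cc2)cc(OCc2ccc(OC)cc2)c1Br | intermediate
5 | {[2,6-dibromo-3,5-bis(4-methoxybenzyloxy)phenyl]methoxy}triisopropylsilane | CC(C)[Si](OCc1c(Br)c(OCc2ccc(OC)cc2)cc(OCc2ccc(OC)cc2)c1Br)(C(C)C)C(C)C | intermediate
6 | 3,5-dimethoxybenzaldehyde | COc1cc(C=O)cc(OC)c1 | starting material
7 | monolithio bromide (aryllithium from 5) | [Li]c1c(CO[Si](C(C)C)(C(C)C)C(C)C)c(Br)c(OCc2ccc(OC)cc2)cc1OCc1ccc(OC)cc1 | intermediate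
8 | bromo lithium alkoxide (mono-adduct, racemic) | [Li]OC(c1cc(OC)cc(OC)c1)c1c(CO[Si](C(C)C)(C(C)C)C(C)C)c(Br)c(OCc2ccc(OC)cc2)cc1OCc1ccc(OC)cc1 | intermediate
9 | lithio lithium alkoxide (racemic) | [Li]OC(c1cc(OC)cc(OC)c1)c1c(CO[Si](C(C)C)(C(C)C)C(C)C)c([Li])c(OCc2ccc(OC)cc2)cc1OCc1ccc(OC)cc1 | intermediate
10 | [2-{[(triisopropylsilyl)oxy]methyl}-4,6-bis(4-methoxybenzyloxy)-1,3-phenylene]bis[(3,5-dimethoxyphenyl)methanol] (diastereomer mixture) | OC(c1cc(OC)cc(OC)c1)c1c(CO[Si](C(C)C)(C(C)C)C(C)C)c(C(O)c2cc(OC)cc(OC)c2)c(OCc2ccc(OC)cc2)cc1OCc1ccc(OC)cc1 | intermediate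
11 | [2-{[(triisopropylsilyl)oxy]methyl}-4,6-bis(4-methoxybenzyloxy)-1,3-phenylene]bis[(3,5-dimethoxyphenyl)methanone] | O=C(c1cc(OC)cc(OC)c1)c1c(CO[Si](C(C)C)(C(C)C)C(C)C)c(C(=O)c2cc(OC)cc(OC)c2)c(OCc2ccc(OC)cc2)cc1OCc1ccc(OC)cc1 | intermediate
12 | bis-hydrazone of 11 (E/Z mixture) | NN=C(c1cc(OC)cc(OC)c1)c1c(CO[Si](C(C)C)(C(C)C)C(C)C)c(C(=NN)c2cc(OC)cc(OC)c2)c(OCc2ccc(OC)cc2)cc1OCc1ccc(OC)cc1 | intermediate
13 | bis-diazo compound from 12 | [N-]=[N+]=C(c1cc(OC)cc(OC)c1)c1c(CO[Si](C(C)C)(C(C)C)C(C)C)c(C(=[N+]=[N-])c2cc(OC)cc(OC)c2)c(OCc2ccc(OC)cc2)cc1OCc1ccc(OC)cc1 | intermediate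
14 | triisopropyl{[(2S,3R,5R,6S)-3,5-bis(3,5-dimethoxyphenyl)-2,6-bis(4-methoxyphenyl)-2,3,5,6-tetrahydrobenzo[1,2-b:5,4-b']difuran-4-yl]methoxy}silane | CC(C)[Si](OCc1c2c(cc3c1[C@@H](c1cc(OC)cc(OC)c1)[C@@H](c1ccc(OC)cc1)O3)O[C@H](c1ccc(OC)cc1)[C@@H]2c1cc(OC)cc(OC)c1)(C(C)C)C(C)C | intermediate
15 | triisopropyl{[(2R,3R,5R,6R)-3,5-bis(3,5-dimethoxyphenyl)-2,6-bis(4-methoxyphenyl)-2,3,5,6-tetrahydrobenzo[1,2-b:5,4-b']difuran-4-yl]methoxy}silane | CC(C)[Si](OCc1c2c(cc3c1[C@@H](c1cc(OC)cc(OC)c1)[C@H](c1ccc(OC)cc1)O3)O[C@@H](c1ccc(OC)cc1)[C@@H]2c1cc(OC)cc(OC)c1)(C(C)C)C(C)C | intermediate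
16 | [(2R,3R,5R,6R)-3,5-bis(3,5-dimethoxyphenyl)-2,6-bis(4-methoxyphenyl)-2,3,5,6-tetrahydrobenzo[1,2-b:5,4-b']difuran-4-yl]methanol | OCc1c2c(cc3c1[C@@H](c1cc(OC)cc(OC)c1)[C@H](c1ccc(OC)cc1)O3)O[C@@H](c1ccc(OC)cc1)[C@@H]2c1cc(OC)cc(OC)c1 | intermediate
17 | (2R,3R,5R,6R)-3,5-bis(3,5-dimethoxyphenyl)-2,6-bis(4-methoxyphenyl)-2,3,5,6-tetrahydrobenzo[1,2-b:5,4-b']difuran-4-carbaldehyde | O=Cc1c2c(cc3c1[C@@H](c1cc(OC)cc(OC)c1)[C@H](c1ccc(OC)cc1)O3)O[C@@H](c1ccc(OC)cc1)[C@@H]2c1cc(OC)cc(OC)c1 | intermediate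
18 | (2,4-dimethoxyphenyl)acetic acid | COc1ccc(CC(=O)O)c(OC)c1 | starting material
19 | dilithium enediolate of 18 | COc1ccc(C=C(O[Li])O[Li])c(OC)c1 | intermediate
20 | 2-(2,4-dimethoxyphenyl)-3-hydroxy-3-[(2R,3R,5R,6R)-3,5-bis(3,5-dimethoxyphenyl)-2,6-bis(4-methoxyphenyl)-2,3,5,6-tetrahydrobenzo[1,2-b:5,4-b']difuran-4-yl]propanoic acid (mixture at the two chain centres) | COc1ccc(C(C(=O)O)C(O)c2c3c(cc4c2[C@@H](c2cc(OC)cc(OC)c2)[C@H](c2ccc(OC)cc2)O4)O[C@@H](c2ccc(OC)cc2)[C@@H]3c2cc(OC)cc(OC)c2)c(OC)c1 | intermediate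
21 | (2R,3R,5R,6R)-4-[(E)-2-(2,4-dimethoxyphenyl)ethenyl]-3,5-bis(3,5-dimethoxyphenyl)-2,6-bis(4-methoxyphenyl)-2,3,5,6-tetrahydrobenzo[1,2-b:5,4-b']difuran | COc1ccc(/C=C/c2c3c(cc4c2[C@@H](c2cc(OC)cc(OC)c2)[C@H](c2ccc(OC)cc2)O4)O[C@@H](c2ccc(OC)cc2)[C@@H]3c2cc(OC)cc(OC)c2)c(OC)c1 | intermediate
22 | octamethyl ether of 23 (all-R) | COc1ccc([C@@H]2Oc3cc4c5c(c3[C@H]2c2cc(OC)cc(OC)c2)C[C@H](c2ccc(OC)cc2OC)c2c(OC)cc(OC)cc2[C@H]5[C@H](c2ccc(OC)cc2)O4)cc1 | intermediate
23 | CNP0154047.1 (all five stereocentres R) | Oc1ccc([C@@H]2Oc3cc4c5c(c3[C@H]2c2cc(O)cc(O)c2)C[C@H](c2ccc(O)cc2O)c2c(O)cc(O)cc2[C@H]5[C@H](c2ccc(O)cc2)O4)cc1 | target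

**Count**

Total steps: 14. Longest linear sequence: 14 steps (1 to 23); compounds 2, 6 and 18 are bought.

**Steps most likely to fail**

Step 6. The ketones of 11 carry two ortho substituents each, so hydrazone condensation may stall. The fallback sets out from dibromide 5. The two bromine–lithium exchanges are run as in step 4, but each aryllithium is added to one equivalent of 3,5-dimethoxybenzonitrile (a linear, unhindered electrophile), and a methanol quench gives the bis(N–H ketimine) F1. Transimination with N2H4·H2O and catalytic AcOH in EtOH at 60 °C, which exchanges at an iminium and not at a carbonyl, releases ammonia and gives bis-hydrazone 12, where the route is rejoined.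

Step 7. The double carbene insertion may give too little of the C2-symmetric isomer or be diverted by the crowded environment. The fallback sets out from diketone 11 and uses no carbene. The phosphazene base P4-t-Bu in toluene at 100 °C deprotonates each 4-methoxybenzylic ether CH2, the carbanion adds to the neighbouring ketone, and loss of water gives the fully aromatic benzodifuran F2. Ionic hydrogenation (Et3SiH, CF3CO2H, CH2Cl2, −20 °C) protonates C3 and delivers hydride to C2, giving the racemic trans,trans silyl ether F3 together with its meso-type diastereomer. That diastereomer is removed on silica, and preparative HPLC on a chiral stationary phase gives 15, where the route is rejoined. This fallback reaches the single enantiomer by resolution, not by asymmetric induction.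

Step 13. Under acid the electron-rich alkene of 21 can also attack a ring-opened dihydrofuran cation and give an indane instead of the seven-membered ring. The fallback sets out from aldehyde 17 and generates the same cation with no alkene present. Wittig reaction with Ph3P=CHOMe gives the enol ether F4, and mild hydrolysis (aqueous oxalic acid, THF) gives the arylacetaldehyde F5. Addition of 2,4-dimethoxyphenylmagnesium bromide at −78 °C gives the carbinol F6 as an epimer mixture. BF3·OEt2 in CH2Cl2 at −40 °C ionises only this doubly activated benzylic alcohol, and Friedel–Crafts closure gives 22, where the route is rejoined.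

**Further compounds**

F1 | step 6 | bis(N–H ketimine): [2-{[(triisopropylsilyl)oxy]methyl}-4,6-bis(4-methoxybenzyloxy)-1,3-phenylene]bis[(3,5-dimethoxyphenyl)methanimine] | N=C(c1cc(OC)cc(OC)c1)c1c(CO[Si](C(C)C)(C(C)C)C(C)C)c(C(=N)c2cc(OC)cc(OC)c2)c(OCc2ccc(OC)cc2)cc1OCc1ccc(OC)cc1
F2 | step 7 | triisopropyl{[3,5-bis(3,5-dimethoxyphenyl)-2,6-bis(4-methoxyphenyl)benzo[1,2-b:5,4-b']difuran-4-yl]methoxy}silane | CC(C)[Si](OCc1c2c(cc3c1c(-c1cc(OC)cc(OC)c1)c(-c1ccc(OC)cc1)o3)oc(-c1ccc(OC)cc1)c2-c1cc(OC)cc(OC)c1)(C(C)C)C(C)C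
F3 | step 7 | racemic trans,trans silyl ether (15 plus its enantiomer) | CC(C)[Si](OCc1c2c(cc3c1[C@@H](c1cc(OC)cc(OC)c1)[C@H](c1ccc(OC)cc1)O3)O[C@@H](c1ccc(OC)cc1)[C@@H]2c1cc(OC)cc(OC)c1)(C(C)C)C(C)C.CC(C)[Si](OCc1c2c(cc3c1[C@H](c1cc(OC)cc(OC)c1)[C@@H](c1ccc(OC)cc1)O3)O[C@H](c1ccc(OC)cc1)[C@H]2c1cc(OC)cc(OC)c1)(C(C)C)C(C)C
F4 | step 13 | (2R,3R,5R,6R)-4-(2-methoxyethenyl)-3,5-bis(3,5-dimethoxyphenyl)-2,6-bis(4-methoxyphenyl)-2,3,5,6-tetrahydrobenzo[1,2-b:5,4-b']difuran (E/Z mixture) | COC=Cc1c2c(cc3c1[C@@H](c1cc(OC)cc(OC)c1)[C@H](c1ccc(OC)cc1)O3)O[C@@H](c1ccc(OC)cc1)[C@@H]2c1cc(OC)cc(OC)c1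
F5 | step 13 | 2-[(2R,3R,5R,6R)-3,5-bis(3,5-dimethoxyphenyl)-2,6-bis(4-methoxyphenyl)-2,3,5,6-tetrahydrobenzo[1,2-b:5,4-b']difuran-4-yl]acetaldehyde | O=CCc1c2c(cc3c1[C@@H](c1cc(OC)cc(OC)c1)[C@H](c1ccc(OC)cc1)O3)O[C@@H](c1ccc(OC)cc1)[C@@H]2c1cc(OC)cc(OC)c1
F6 | step 13 | 1-(2,4-dimethoxyphenyl)-2-[(2R,3R,5R,6R)-3,5-bis(3,5-dimethoxyphenyl)-2,6-bis(4-methoxyphenyl)-2,3,5,6-tetrahydrobenzo[1,2-b:5,4-b']difuran-4-yl]ethanol (carbinol epimers) | COc1ccc(C(O)Cc2c3c(cc4c2[C@@H](c2cc(OC)cc(OC)c2)[C@H](c2ccc(OC)cc2)O4)O[C@@H](c2ccc(OC)cc2)[C@@H]3c2cc(OC)cc(OC)c2)c(OC)c1
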